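Assumption: the SMILES is taken exactly as drawn (cis-4,5-diol, 4S,5R, on the cyclohexenone; 6R methyl centre in the dienamide), and glutaconaldehyde potassium salt, TIPS-EBX and (S)-3-bromo-2-methylpropan-1-ol are taken as catalogue compounds.

## Retrosynthetic overview

1. Target ⇒ acetonide 29 ⇒ Stille disconnection inside the triene: core alkyne 19 + bromodienamide 27, which already carries the aminocyclopentenone ring.
2. 19 ⇒ C2–N bond: iodoenone 9 + dienamide 17 by copper-catalysed amidation. 17 comes from (S)-3-bromo-2-methylpropan-1-ol by Grignard coupling, oxidation/Wittig and HWE.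
3. 9 ⇒ key C4–C bond: photochemical γ-C–H alkynylation of enone 6 with retention. The C5 centre of quinic acid directs the quaternary C4 through the cis-fused dioxolane.
4. Rings: the cyclohexenone (ring A) is bought as (−)-quinic acid and the cyclopentenone (ring B) as cyclopentane-1,3-dione. Only a temporary lactone and dioxolane are formed (step 1); the dioxolane is opened last.

## Route

Step 1
Reactants: 1 (−)-quinic acid
Product: 2 3,4-O-isopropylidene-1,5-quinic lactone
Conditions: 2,2-dimethoxypropane (3 equiv), TsOH·H2O (5 mol%), acetone, reflux, 3 h; NaHCO3 quench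
Reagents that add atoms: 2,2-dimethoxypropane, COC(C)(C)OC
Why: Acid-catalysed lactonisation onto the 5-OH cis to the carboxyl and ketalisation of the cis-3,4-diol occur in one pot without touching any stereocentre.

Step 2
Reactants: 2 3,4-O-isopropylidene-1,5-quinic lactone
Product: 4 (3R,4S,5R)-3-hydroxy-4,5-(isopropylidenedioxy)cyclohexan-1-one, via triol 3 (not isolated)
Conditions: NaBH4 (2.5 equiv), EtOH, 0 °C to rt; AcOH to pH 6; then NaIO4 (1.3 equiv), pH 7 phosphate buffer, H2O, 0 °C to rt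
Reagents that add atoms: none
Why: Borohydride reduction of the strained lactone gives the only free vicinal diol, and its periodate (Malaprade) cleavage excises the former carboxyl carbon while leaving the three ring stereocentres of quinic acid untouched.

Step 3
Reactants: 4 (3R,4S,5R)-3-hydroxy-4,5-(isopropylidenedioxy)cyclohexan-1-one
Product: 6 (4S,5R)-4,5-(isopropylidenedioxy)cyclohex-2-en-1-one, via mesylate 5 (not isolated)
Conditions: MsCl (1.3 equiv), Et3N (3 equiv), CH2Cl2, 0 °C to rt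
Reagents that add atoms: none
Why: Mesylation of the β-hydroxyl and E1cB elimination under the same mild amine base give the enone, with C4 and C5 keeping the quinic acid configuration.

Step 4
Reactants: 6 (4S,5R)-4,5-(isopropylidenedioxy)cyclohex-2-en-1-one; 7 TIPS-EBX, 1-[(triisopropylsilyl)ethynyl]-1,2-benziodoxol-3(1H)-one
Product: 8 (4R,5R)-4,5-(isopropylidenedioxy)-4-[(triisopropylsilyl)ethynyl]cyclohex-2-en-1-one
Conditions: 7 (1.5 equiv), (Bu4N)4[W10O32] (4 mol%), degassed MeCN (0.1 M), 390 nm LEDs, 25 °C, Ar, 16 h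
Reagents that add atoms: none
Why: Proposed new method: excited decatungstate abstracts the weakest C–H of 6, the tertiary C4–H that is both allylic (γ to the enone) and α to oxygen, the resulting captodative radical reacts at its nucleophilic α-oxy terminus C4 (not at C2) with the electrophilic alkyne of 7 by addition and β-elimination of the iodanyl radical, which takes the hydrogen back from the reduced tungstate, and the new C–C bond forms on the face the hydrogen left because only that face keeps the dioxolane cis-fused and is not shielded by it, so the C5 centre from quinic acid fixes the quaternary C4 with retention (the descriptor changes from S to R by priority only); the closest known reaction type is the decatungstate- or diaryl-ketone-photocatalysed C(sp3)–H alkynylation of ethers with ethynylbenziodoxolones or alkynyl sulfones, which has not been shown for the γ-C–H of an enone or for a stereoretentive quaternary centre.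

Step 5
Reactants: 8 (4R,5R)-4,5-(isopropylidenedioxy)-4-[(triisopropylsilyl)ethynyl]cyclohex-2-en-1-one
Product: 9 (4R,5R)-2-iodo-4,5-(isopropylidenedioxy)-4-[(triisopropylsilyl)ethynyl]cyclohex-2-en-1-one
Conditions: I2 (1.6 equiv), pyridine–CH2Cl2 (1:1), 0 °C to rt; Na2S2O3 work-up
Reagents that add atoms: iodine, II
Why: Johnson α-iodination of the enone (pyridine conjugate addition, iodination of the enolate, elimination) tolerates the silyl alkyne and the acetonide and involves no stereocentre.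

Step 6
Reactants: 10 (S)-3-bromo-2-methylpropan-1-ol; 11 n-propylmagnesium chloride
Product: 12 (R)-2-methylhexan-1-ol
Conditions: 11 (3 equiv), Li2CuCl4 (3 mol%), THF, −78 to 0 °C; NH4Cl work-up
Reagents that add atoms: none
Why: Kochi-type copper-catalysed sp3–sp3 Grignard coupling at the primary bromide, with the alcohol masked as its magnesium alkoxide by the first equivalent, leaves the stereocentre untouched (S becomes R by priority only).

Step 7
Reactants: 12 (R)-2-methylhexan-1-ol; 13 2-(triphenylphosphoranylidene)propanal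
Product: 15 (2E,4R)-2,4-dimethyloct-2-enal, via (R)-2-methylhexanal 14 (not isolated)
Conditions: 2-iodoxybenzoic acid (IBX, 1.5 equiv), EtOAc, 75 °C, 3 h; filter; 13 (1.2 equiv) added to the filtrate, reflux, 16 h
Reagents that add atoms: none
Why: Neutral IBX oxidation followed by Wittig olefination with the formyl-stabilised ylide gives the (E)-trisubstituted enal without isolating or epimerising the volatile α-branched aldehyde.

Step 8
Reactants: 15 (2E,4R)-2,4-dimethyloct-2-enal; 16 diethyl (2-amino-2-oxoethyl)phosphonate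
Product: 17 (2E,4E,6R)-4,6-dimethyldeca-2,4-dienamide
Conditions: 16 (1.2 equiv), t-BuOK (1.2 equiv), THF, 0 °C to rt
Reagents that add atoms: none
Why: Horner–Wadsworth–Emmons olefination with the carbamoyl phosphonate sets the (2E) double bond and delivers the primary amide directly.

Step 9
Reactants: 9 (4R,5R)-2-iodo-4,5-(isopropylidenedioxy)-4-[(triisopropylsilyl)ethynyl]cyclohex-2-en-1-one; 17 (2E,4E,6R)-4,6-dimethyldeca-2,4-dienamide
Product: 18 (2E,4E,6R)-N-[(3R,4R)-3,4-(isopropylidenedioxy)-6-oxo-3-[(triisopropylsilyl)ethynyl]cyclohex-1-en-1-yl]-4,6-dimethyldeca-2,4-dienamide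
Conditions: 17 (1.2 equiv), CuI (10 mol%), N,N'-dimethylethylenediamine (20 mol%), K2CO3 (2 equiv), toluene, 60 °C
Reagents that add atoms: none
Why: Goldberg-type copper-catalysed C–N coupling of the vinyl iodide with the primary amide (achiral diamine ligand) installs the enamide, and the weak heterogeneous base in toluene limits β-elimination of the C5 oxygen.

Step 10
Reactants: 18 (2E,4E,6R)-N-[(3R,4R)-3,4-(isopropylidenedioxy)-6-oxo-3-[(triisopropylsilyl)ethynyl]cyclohex-1-en-1-yl]-4,6-dimethyldeca-2,4-dienamide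
Product: 19 (2E,4E,6R)-N-[(3R,4R)-3-ethynyl-3,4-(isopropylidenedioxy)-6-oxocyclohex-1-en-1-yl]-4,6-dimethyldeca-2,4-dienamide
Conditions: Bu4NF (1.2 equiv), AcOH (1.2 equiv), THF, 0 °C to rt
Reagents that add atoms: none
Why: Fluoride-induced protodesilylation of the alkynylsilane, buffered with acetic acid so that the base-sensitive β-alkoxy ketone survives.

Step 11
Reactants: 20 cyclopentane-1,3-dione
Product: 21 2-(hydroxyimino)cyclopentane-1,3-dione
Conditions: NaNO2 (1.05 equiv), aq HCl, 0–5 °C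
Reagents that add atoms: sodium nitrite, [Na+].[O-]N=O
Why: Nitrosation of the enolic 1,3-dione at C2 gives the oxime tautomer.

Step 12
Reactants: 21 2-(hydroxyimino)cyclopentane-1,3-dione
Product: 22 2-amino-3-hydroxycyclopent-2-en-1-one hydrochloride
Conditions: H2 (1 atm), 10% Pd/C, MeOH, HCl (1.1 equiv), rt
Reagents that add atoms: hydrogen chloride, Cl
Why: Catalytic hydrogenation of the oxime gives the primary amine, trapped as its stable hydrochloride.

Step 13
Reactants: 23 glutaconaldehyde potassium salt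
Product: 24 (2E,4E)-5-bromopenta-2,4-dienal
Conditions: PPh3 (1.1 equiv), Br2 (1.1 equiv), CH2Cl2, 0 °C; then 23, 0 °C to rt
Reagents that add atoms: bromine, BrBr
Why: Deoxybromination of the dienolate oxygen by Ph3PBr2 gives the vinyl bromide in its thermodynamic E,E geometry.

Step 14
Reactants: 24 (2E,4E)-5-bromopenta-2,4-dienal
Product: 25 (2E,4E)-5-bromopenta-2,4-dienoic acid
Conditions: NaClO2 (1.5 equiv), NaH2PO4, 2-methylbut-2-ene, t-BuOH–H2O, 0 °C to rt
Reagents that add atoms: sodium chlorite, [Na+].[O-]Cl=O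
Why: Pinnick oxidation converts the aldehyde into the acid without touching the bromodiene.

Step 15
Reactants: 25 (2E,4E)-5-bromopenta-2,4-dienoic acid; 22 2-amino-3-hydroxycyclopent-2-en-1-one hydrochloride
Product: 27 (2E,4E)-5-bromo-N-(2-hydroxy-5-oxocyclopent-1-en-1-yl)penta-2,4-dienamide, via acid chloride 26 (not isolated)
Conditions: (COCl)2 (1.2 equiv), DMF (cat), CH2Cl2, 0 °C to rt; then 22, Et3N (3 equiv), DMAP (cat), CH2Cl2–DMF, 0 °C to rt
Reagents that add atoms: none
Why: Acid chloride formation and N-acylation of the amine give the amide, any enol ester formed first rearranging from O to N under the DMAP conditions.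

Step 16
Reactants: 19 (2E,4E,6R)-N-[(3R,4R)-3-ethynyl-3,4-(isopropylidenedioxy)-6-oxocyclohex-1-en-1-yl]-4,6-dimethyldeca-2,4-dienamide; 27 (2E,4E)-5-bromo-N-(2-hydroxy-5-oxocyclopent-1-en-1-yl)penta-2,4-dienamide
Product: 29 (2E,4E,6R)-N-[(3S,4R)-3-[(1E,3E,5E)-7-[(2-hydroxy-5-oxocyclopent-1-en-1-yl)amino]-7-oxohepta-1,3,5-trien-1-yl]-3,4-(isopropylidenedioxy)-6-oxocyclohex-1-en-1-yl]-4,6-dimethyldeca-2,4-dienamide, via vinylstannane 28 (not isolated)
Conditions: PdCl2(PPh3)2 (5 mol%), Bu3SnH (1.1 equiv, slow addition), THF, 0 °C; then 27 (1.1 equiv), Pd2(dba)3 (5 mol%), AsPh3 (20 mol%), DMF, rt, dark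
Reagents that add atoms: none
Why: Palladium-catalysed syn-hydrostannation puts tin on the unhindered alkyne terminus to give the (E)-vinylstannane, and Stille coupling with the bromodiene proceeds with retention of all alkene geometries to give the E,E,E-triene.

Step 17
Reactants: 29 (2E,4E,6R)-N-[(3S,4R)-3-[(1E,3E,5E)-7-[(2-hydroxy-5-oxocyclopent-1-en-1-yl)amino]-7-oxohepta-1,3,5-trien-1-yl]-3,4-(isopropylidenedioxy)-6-oxocyclohex-1-en-1-yl]-4,6-dimethyldeca-2,4-dienamide
Product: 30 (2E,4E,6R)-N-[(3S,4R)-3,4-dihydroxy-3-[(1E,3E,5E)-7-[(2-hydroxy-5-oxocyclopent-1-en-1-yl)amino]-7-oxohepta-1,3,5-trien-1-yl]-6-oxocyclohex-1-en-1-yl]-4,6-dimethyldeca-2,4-dienamide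
Conditions: AcOH–H2O (4:1), 40 °C
Reagents that add atoms: none
Why: Acid-catalysed acetonide hydrolysis cleaves at the ketal carbon, not at the tertiary C–O bond, whose cation would be flanked by the enone and the acyl-terminated triene, so the cis-diol configuration is kept.

## Compound list

1 | (−)-quinic acid, (1S,3R,4S,5R)-1,3,4,5-tetrahydroxycyclohexane-1-carboxylic acid | OC(=O)[C@]1(O)C[C@@H](O)[C@@H](O)[C@H](O)C1 | starting material
2 | 3,4-O-isopropylidene-1,5-quinic lactone (all centres as in 1) | O[C@@]12C[C@H]3OC(C)(C)O[C@H]3[C@@H](C1)OC2=O | intermediate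
3 | triol from reduction of the lactone of 2 to CH2OH and OH (ring centres as in 2) | OC[C@]1(O)C[C@H]2OC(C)(C)O[C@H]2[C@H](O)C1 | intermediate
4 | (3R,4S,5R)-3-hydroxy-4,5-(isopropylidenedioxy)cyclohexan-1-one | O=C1C[C@H]2OC(C)(C)O[C@H]2[C@H](O)C1 | intermediate
5 | 3-O-mesylate of 4 | O=C1C[C@H]2OC(C)(C)O[C@H]2[C@H](OS(C)(=O)=O)C1 | intermediate
6 | (4S,5R)-4,5-(isopropylidenedioxy)cyclohex-2-en-1-one | O=C1C=C[C@@H]2OC(C)(C)O[C@@H]2C1 | intermediate
7 | TIPS-EBX, 1-[(triisopropylsilyl)ethynyl]-1,2-benziodoxol-3(1H)-one | CC(C)[Si](C#CI1OC(=O)c2ccccc12)(C(C)C)C(C)C | starting material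
8 | (4R,5R)-4,5-(isopropylidenedioxy)-4-[(triisopropylsilyl)ethynyl]cyclohex-2-en-1-one | O=C1C=C[C@]2(C#C[Si](C(C)C)(C(C)C)C(C)C)OC(C)(C)O[C@@H]2C1 | intermediate
9 | (4R,5R)-2-iodo-4,5-(isopropylidenedioxy)-4-[(triisopropylsilyl)ethynyl]cyclohex-2-en-1-one | O=C1C(I)=C[C@]2(C#C[Si](C(C)C)(C(C)C)C(C)C)OC(C)(C)O[C@@H]2C1 | intermediate
10 | (S)-3-bromo-2-methylpropan-1-ol | OC[C@H](C)CBr | starting material
11 | n-propylmagnesium chloride | CCC[Mg]Cl | starting material
12 | (R)-2-methylhexan-1-ol | OC[C@H](C)CCCC | intermediate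
13 | 2-(triphenylphosphoranylidene)propanal | CC(C=O)=P(c1ccccc1)(c1ccccc1)c1ccccc1 | starting material
14 | (R)-2-methylhexanal | CCCC[C@@H](C)C=O | intermediate
15 | (2E,4R)-2,4-dimethyloct-2-enal | CCCC[C@@H](C)/C=C(C)/C=O | intermediate
16 | diethyl (2-amino-2-oxoethyl)phosphonate | CCOP(=O)(CC(N)=O)OCC | starting material
17 | (2E,4E,6R)-4,6-dimethyldeca-2,4-dienamide | CCCC[C@@H](C)/C=C(C)/C=C/C(N)=O | intermediate
18 | (2E,4E,6R)-N-[(3R,4R)-3,4-(isopropylidenedioxy)-6-oxo-3-[(triisopropylsilyl)ethynyl]cyclohex-1-en-1-yl]-4,6-dimethyldeca-2,4-dienamide | CCCC[C@@H](C)/C=C(C)/C=C/C(=O)NC1=C[C@]2(C#C[Si](C(C)C)(C(C)C)C(C)C)OC(C)(C)O[C@@H]2CC1=O | intermediate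
19 | (2E,4E,6R)-N-[(3R,4R)-3-ethynyl-3,4-(isopropylidenedioxy)-6-oxocyclohex-1-en-1-yl]-4,6-dimethyldeca-2,4-dienamide | CCCC[C@@H](C)/C=C(C)/C=C/C(=O)NC1=C[C@]2(C#C)OC(C)(C)O[C@@H]2CC1=O | intermediate
20 | cyclopentane-1,3-dione | O=C1CCC(=O)C1 | starting material
21 | 2-(hydroxyimino)cyclopentane-1,3-dione | O=C1CCC(=O)C1=NO | intermediate
22 | 2-amino-3-hydroxycyclopent-2-en-1-one hydrochloride | NC1=C(O)CCC1=O.Cl | intermediate
23 | glutaconaldehyde potassium salt, potassium (1E,3E)-5-oxopenta-1,3-dien-1-olate | [K+].[O-]/C=C/C=C/C=O | starting material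
24 | (2E,4E)-5-bromopenta-2,4-dienal | Br/C=C/C=C/C=O | intermediate
25 | (2E,4E)-5-bromopenta-2,4-dienoic acid | Br/C=C/C=C/C(O)=O | intermediate
26 | (2E,4E)-5-bromopenta-2,4-dienoyl chloride | Br/C=C/C=C/C(Cl)=O | intermediate
27 | (2E,4E)-5-bromo-N-(2-hydroxy-5-oxocyclopent-1-en-1-yl)penta-2,4-dienamide | Br/C=C/C=C/C(=O)NC1=C(O)CCC1=O | intermediate
28 | (E)-vinylstannane: 19 with the ethynyl group replaced by (E)-2-(tributylstannyl)ethenyl | CCCC[C@@H](C)/C=C(C)/C=C/C(=O)NC1=C[C@]2(/C=C/[Sn](CCCC)(CCCC)CCCC)OC(C)(C)O[C@@H]2CC1=O | intermediate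
29 | (2E,4E,6R)-N-[(3S,4R)-3-[(1E,3E,5E)-7-[(2-hydroxy-5-oxocyclopent-1-en-1-yl)amino]-7-oxohepta-1,3,5-trien-1-yl]-3,4-(isopropylidenedioxy)-6-oxocyclohex-1-en-1-yl]-4,6-dimethyldeca-2,4-dienamide | CCCC[C@@H](C)/C=C(C)/C=C/C(=O)NC1=C[C@]2(/C=C/C=C/C=C/C(=O)NC3=C(O)CCC3=O)OC(C)(C)O[C@@H]2CC1=O | intermediate
30 | (2E,4E,6R)-N-[(3S,4R)-3,4-dihydroxy-3-[(1E,3E,5E)-7-[(2-hydroxy-5-oxocyclopent-1-en-1-yl)amino]-7-oxohepta-1,3,5-trien-1-yl]-6-oxocyclohex-1-en-1-yl]-4,6-dimethyldeca-2,4-dienamide | CCCC[C@@H](C)/C=C(C)/C=C/C(=O)NC1=C[C@@](O)(/C=C/C=C/C=C/C(=O)NC2=C(O)CCC2=O)[C@H](O)CC1=O | target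

## Step count and risks

Total step count: 17. Longest linear sequence: 9 steps from (−)-quinic acid (steps 1, 2, 3, 4, 5, 9, 10, 16, 17).

The three steps most likely to fail:

Step 4 (the new photochemical C–H alkynylation). The risks are hydrogen abstraction at C5–H instead of C4–H, coupling of the delocalised radical at C2, or sluggish addition of the stabilised radical to 7. The fallback uses known chemistry, sets out from 1 and comes back at 8. Compound 1 is lactonised (TsOH, toluene–DMF, reflux) to quinic acid 1,5-lactone F1. Its equatorial 3-OH is silylated (TBSCl, imidazole, DMF, 0 °C) to the 3-O-TBS lactone F2, and Dess–Martin oxidation gives the 4-ketone F3. LiC≡CSi(iPr)3 with CeCl3 (3 equiv, THF, −78 °C) adds to the ketone from the face opposite the lactone bridge to give the tertiary alkynyl carbinol F4. Its new 4-OH is cis to the C5 lactone oxygen; this pair becomes the cis-diol of the target, with the ring numbered the other way round. Methanolic HCl followed by 2,2-dimethoxypropane opens the lactone, removes the TBS group and ketalises the cis-4,5-diol to give the methyl ester acetonide F5. NaBH4 reduces the ester to the triol F6, NaIO4 cleaves its 1,2-diol to the β-hydroxy ketone F7, and MsCl/Et3N eliminates through the mesylate F8 to give 8.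

Step 9 (copper-catalysed amidation). The risks are base-induced loss of the C5 oxygen by β-elimination from the C6 enolate and slow coupling next to the quaternary centre. The fallback sets out from 9 (and from 15 for the acyl part) and comes back at 18. The vinyl iodide is converted into the 2-azido enone F9 (NaN3, CuI, sodium ascorbate (NaC6H7O6), N,N'-dimethylethylenediamine, EtOH–H2O, rt). Staudinger reduction (PPh3, THF–H2O) gives the 2-amino enone F10. Enal 15 is condensed with malonic acid (Doebner–Knoevenagel, pyridine, piperidine) to (2E,4E,6R)-4,6-dimethyldeca-2,4-dienoic acid F11, which (COCl)2 converts into (2E,4E,6R)-4,6-dimethyldeca-2,4-dienoyl chloride F12. N-acylation of the amine with this chloride (pyridine, CH2Cl2, 0 °C) gives 18, so the amide is made by acylation instead of C–N coupling.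

Step 16 (one-pot hydrostannation and Stille coupling). The risks are the wrong stannane regioisomer, reduction of the enone by the tin hydride, and protodestannylation by the acidic enol of 27. The fallback sets out from 19 and comes back at 29. Semi-hydrogenation (H2, Pd/CaCO3 poisoned with Pb(OAc)2, quinoline, EtOAc) gives the 4-vinyl compound F13. A Heck reaction with 27 (Pd(OAc)2, P(o-tol)3, Ag2CO3, DMF, 50 °C) then joins the two alkenes with the new double bond E to give 29.

## Further compounds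

F1 | step 4 | quinic acid 1,5-lactone (1,5-quinide) | O[C@@]12C[C@@H](O)[C@@H](O)[C@@H](C1)OC2=O
F2 | step 4 | 3-O-(tert-butyldimethylsilyl)-1,5-quinide | O[C@@]12C[C@@H](O[Si](C)(C)C(C)(C)C)[C@@H](O)[C@@H](C1)OC2=O
F3 | step 4 | 3-O-(tert-butyldimethylsilyl)-4-oxo-1,5-quinide | O[C@@]12C[C@@H](O[Si](C)(C)C(C)(C)C)C(=O)[C@@H](C1)OC2=O
F4 | step 4 | 4-epi-4-C-[(triisopropylsilyl)ethynyl]-3-O-(tert-butyldimethylsilyl)-1,5-quinide (4-OH cis to the C5 lactone oxygen) | O[C@@]12C[C@@H](O[Si](C)(C)C(C)(C)C)[C@@](O)(C#C[Si](C(C)C)(C(C)C)C(C)C)[C@@H](C1)OC2=O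
F5 | step 4 | methyl 1,3-dihydroxy-4,5-(isopropylidenedioxy)-4-[(triisopropylsilyl)ethynyl]cyclohexane-1-carboxylate (4,5-dioxolane cis-fused, 3-OH trans to the C4 oxygen) | COC(=O)[C@]1(O)C[C@@H](O)[C@]2(C#C[Si](C(C)C)(C(C)C)C(C)C)OC(C)(C)O[C@@H]2C1
F6 | step 4 | triol from reduction of the ester of F5 to CH2OH | OC[C@]1(O)C[C@@H](O)[C@]2(C#C[Si](C(C)C)(C(C)C)C(C)C)OC(C)(C)O[C@@H]2C1
F7 | step 4 | 3-hydroxy-4,5-(isopropylidenedioxy)-4-[(triisopropylsilyl)ethynyl]cyclohexan-1-one (β-hydroxy ketone, ring centres as in F5) | O=C1C[C@@H](O)[C@]2(C#C[Si](C(C)C)(C(C)C)C(C)C)OC(C)(C)O[C@@H]2C1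
F8 | step 4 | 3-O-mesylate of F7 | O=C1C[C@@H](OS(C)(=O)=O)[C@]2(C#C[Si](C(C)C)(C(C)C)C(C)C)OC(C)(C)O[C@@H]2C1
F9 | step 9 | (4R,5R)-2-azido-4,5-(isopropylidenedioxy)-4-[(triisopropylsilyl)ethynyl]cyclohex-2-en-1-one | [N-]=[N+]=NC1=C[C@]2(C#C[Si](C(C)C)(C(C)C)C(C)C)OC(C)(C)O[C@@H]2CC1=O
F10 | step 9 | (4R,5R)-2-amino-4,5-(isopropylidenedioxy)-4-[(triisopropylsilyl)ethynyl]cyclohex-2-en-1-one | NC1=C[C@]2(C#C[Si](C(C)C)(C(C)C)C(C)C)OC(C)(C)O[C@@H]2CC1=O
F11 | step 9 | (2E,4E,6R)-4,6-dimethyldeca-2,4-dienoic acid | CCCC[C@@H](C)/C=C(C)/C=C/C(O)=O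
F12 | step 9 | (2E,4E,6R)-4,6-dimethyldeca-2,4-dienoyl chloride | CCCC[C@@H](C)/C=C(C)/C=C/C(Cl)=O
F13 | step 16 | (2E,4E,6R)-N-[(3S,4R)-3-ethenyl-3,4-(isopropylidenedioxy)-6-oxocyclohex-1-en-1-yl]-4,6-dimethyldeca-2,4-dienamide | CCCC[C@@H](C)/C=C(C)/C=C/C(=O)NC1=C[C@]2(C=C)OC(C)(C)O[C@@H]2CC1=O
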